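All runs are simulated for substances that don't exist; the scatter is artificial.

By 1.33 min the spring run had lost 5.80 mM of solid substrate and the dusk run 5.72 mM, although their charges were 10 mM and 40 mM. Loss of solid therefore looks zero-order in the charge. The mean read over the dusk curve is 3.84 mM min⁻¹, which, carried to the flask, is 0.192 min⁻¹ of the charge. The flask's charge over this mean rate is 5.21 min, its clearing time. The dusk stretch after 3.00 min, slower than that mean, gives 5.39 min instead.

Two times matter: the clearing time and the asked 8.0 min, with a ratio of 0.651. By this reckoning the flask has 2.79 min after clearing. The spring run read 93.5% side product 0.396 min past its reckoned clearing and 98.1% at 5.40 min past it. My reckoning places the flask's side product between these two readings.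

in all of them: gas 0.97 mM (held)
- spring: solid substrate 10 mM; capture agent 2 mM; run made earlier
- dusk: solid substrate 40 mM; capture agent 2 mM; run made earlier
- flask: solid substrate 20 mM; capture agent 2.00 mM; time 8.0 min

| run | time / min | solid substrate / % | side product / % | target / % | trapped intermediate / % | intermediate C / % | intermediate B / % | intermediate A / % |
|---|---|---|---|---|---|---|---|---|
| spring | 0.667 | 67.9 | 15.4 | 0.2 | 0.8 | 0.4 | 0 | 0.4 |
| spring | 1.33 | 42.0 | 38.8 | 0.5 | 0.3 | 0 | 0.7 | 0 |
| spring | 3.00 | 0 | 93.5 | 0 | 0 | 0 | 0.3 | 1.6 |
| spring | 8.00 | 0 | 98.1 | 1.1 | 0 | 0.3 | 0 | 0.5 |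
| dusk | 0.667 | 92.1 | 3.3 | 0 | 0 | 0.7 | 0.4 | 0 |
| dusk | 1.33 | 85.7 | 9.7 | 0 | 0 | 0 | 0.6 | 0.2 |
| dusk | 3.00 | 69.6 | 26.0 | 0 | 0.2 | 0 | 0 | 0.1 |
| dusk | 8.00 | 23.2 | 72.6 | 1.2 | 0 | 0.2 | 0.4 | 0 |

(standard deviation of a reading: 0.5 percentage points)

- solid, in amounts per volume of the solution: solid substrate
- at the start none of the solid substrate is in solution
- at the start none of the gas is in solution
- a reading or a percentage of intermediate A is of its free form alone

1. the largest share of what was charged as solid substrate, at 8.0 min belongs to (target / trapped intermediate / intermediate C / intermediate B / side product / intermediate A)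
2. the largest share itself, whichever of these holds it, in percent of the solid substrate charged

The forecast names side product at 98.3%, reasoning that “the solid should be gone at about 5 min”.

The flask gives side product at 98.1%, with target at 1.49%.

    reagent + intermediate B ⇌ intermediate C (K = 38000 M⁻¹, k = 12.0 M⁻¹ s⁻¹)
    reagent + intermediate B → target (k = 83.0 M⁻¹ s⁻¹)
    reagent + intermediate A → intermediate B (k = 12.0 M⁻¹ s⁻¹)
    starting material ⇌ intermediate A (K = 4.10, k = 6.60 × 10⁻⁴ s⁻¹)
    starting material + reagent → side product (k = 40.0 M⁻¹ s⁻¹)
    solid substrate ⇌ starting material, rate k6*(cs6 - [starting material]) while solid is left; crystals form when [starting material] > cs6 (solubility = 5.00 mM, k = 0.0200 s⁻¹)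
    gas ⇌ reagent, rate k7*(csat - [reagent]) (kL = 0.500 s⁻¹)
    capture agent + intermediate A → trapped intermediate (k = 0.220 M⁻¹ s⁻¹)

The neighbour flask holds 50 mM of solid substrate, all else as in the flask. Its clearing time is 13.0 min, so 8.0 min covers 61.5% of its charge and should leave 38.5% as solid. That neighbour holds 37.9% solid substrate and 3.68% starting material at that time, and its side product stands at 57.3%.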